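**Plan**
- Ring A of this 3-methoxyflavone carries para oxygens at C5 and C8, a third oxygen at C7 and hydrogen at C6. That is the pattern a 3-alkoxycyclobutenedione leaves behind when a 4-hydroxycyclobutenone is ring-expanded to a hydroquinone.
- Retrosynthesis: the O–C bonds go first (4'-O-acyl, 5-O-methyl, 7-O-prenyl, 8-O-methyl). Ring A is then cut at C8–C8a and C4a–C5 into a C6-metalated 2-aryl-3-methoxypyran-4-one and 3-isopropoxycyclobutenedione. The pyranone is cut at C2–C1' (cross-coupling).
- Forward: ring C (the pyranone, from pyromeconic acid) is there from the start, ring B is attached by Suzuki coupling, and ring A is closed last by the benzannulation. The three ring-A oxygens are then addressed one at a time (8-OMe, 7-O-prenyl, 5-OMe).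
- Stereochemistry: there is none to set. The only transient stereo-elements (the carbinol of the cyclobutenone adduct, the Z-dienylketene) disappear on aromatisation.

Key step: step 7

Remark: the target has no stereocentre and no stereogenic double bond, so "single enantiomer" is read as the one achiral constitution drawn. Compounds 1, 4 and 7 are taken to be purchasable.

**Route**

Step 1
Reactants: 1 3-hydroxy-4H-pyran-4-one (pyromeconic acid)
Product: 2 2-bromo-3-hydroxy-4H-pyran-4-one
Conditions: NBS (1.05 equiv), MeCN, 0 °C → rt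
Reagents that add atoms: N-bromosuccinimide, O=C1CCC(=O)N1Br
Why: Electrophilic bromination of the enolic 3-hydroxypyranone should go to C2, the enol β-carbon next to the ring oxygen, as is known for pyromeconic and kojic acids.

Step 2
Reactants: 2 2-bromo-3-hydroxy-4H-pyran-4-one
Product: 3 2-bromo-3-methoxy-4H-pyran-4-one
Conditions: MeI (1.5 equiv), K2CO3, DMF, rt
Reagents that add atoms: iodomethane, CI
Why: Williamson O-methylation of the acidic enolic hydroxyl is standard for 3-hydroxypyranones, and carbonate at room temperature should not displace the vinylogous acyl bromide.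

Step 3
Reactants: 3 2-bromo-3-methoxy-4H-pyran-4-one; 4 2-methoxy-4-(4,4,5,5-tetramethyl-1,3,2-dioxaborolan-2-yl)phenol
Product: 5 2-(4-hydroxy-3-methoxyphenyl)-3-methoxy-4H-pyran-4-one
Conditions: Pd(dppf)Cl2 (5 mol %), K2CO3 (3 equiv), 1,4-dioxane/H2O (4:1), degassed, 80 °C
Reagents that add atoms: none
Why: Suzuki–Miyaura coupling; the C2–Br bond is a vinylogous acyl bromide that should undergo oxidative addition readily, and the electron-rich boronate couples with its phenol unprotected under aqueous carbonate.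

Step 4
Reactants: 5 2-(4-hydroxy-3-methoxyphenyl)-3-methoxy-4H-pyran-4-one
Product: 6 2-methoxy-4-(3-methoxy-4-oxo-4H-pyran-2-yl)phenyl pivalate
Conditions: PivCl (1.2 equiv), Et3N, DMAP (cat.), CH2Cl2, 0 °C → rt
Reagents that add atoms: pivaloyl chloride, CC(C)(C)C(Cl)=O
Why: DMAP-catalysed O-acylation of the phenol; the pivalate is chosen because it has no α-hydrogen and a hindered carbonyl (inert to LiTMP and to a vinyl-lithium at −78 °C), should survive BCl3 and carbonate alkylations, and leaves by mild methanolysis at the end.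

Step 5
Reactants: 7 3,4-diisopropoxycyclobut-3-ene-1,2-dione (diisopropyl squarate)
Product: 8 4-hydroxy-2,3-diisopropoxycyclobut-2-en-1-one (racemic)
Conditions: LiAlH(Ot-Bu)3 (1.05 equiv), THF, −78 → 0 °C; cold 1 M HCl quench
Reagents that add atoms: none
Why: Mono-reduction of one squarate carbonyl with the mild hydride LiAlH(Ot-Bu)3 (1,2-reduction that stops at the hydroxycyclobutenone) is the established first half of the semisquarate preparation; the carbinol centre is racemic and is destroyed in step 6.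

Step 6
Reactants: 8 4-hydroxy-2,3-diisopropoxycyclobut-2-en-1-one
Product: 9 3-isopropoxycyclobut-3-ene-1,2-dione
Conditions: conc. HCl (cat.), CH2Cl2, rt
Reagents that add atoms: none
Why: Acid-catalysed allylic transposition and hydrolysis: ionisation of the C4 hydroxyl gives an alkoxy-stabilised cyclobutenyl cation that takes up water at C2 and expels isopropanol, the known way from squarate reduction products to 3-alkoxycyclobutenediones.

Step 7
Reactants: 6 2-methoxy-4-(3-methoxy-4-oxo-4H-pyran-2-yl)phenyl pivalate; 9 3-isopropoxycyclobut-3-ene-1,2-dione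
Product: 13 5,8-dihydroxy-7-isopropoxy-3-methoxy-2-(3-methoxy-4-pivaloyloxyphenyl)chromen-4-one, via C6-lithiated pyranone 10 (not isolated), via 4-hydroxycyclobutenone adduct 11 (not isolated), via (Z)-dienylketene 12 (not isolated)
Conditions: n-BuLi/2,2,6,6-tetramethylpiperidine (LiTMP, 1.1 equiv), THF, −78 °C, 20 min; cannulate into 9 (1.2 equiv), THF, −78 °C; aq. NH4Cl at −78 °C, extractive work-up; crude adduct in degassed toluene, 110 °C, Ar
Reagents that add atoms: none
Why: Proposed new method: LiTMP should remove the most acidic ring proton of 6 (C6–H next to the ring oxygen, as in the known C2-lithiation of chromones), and the vinyl-lithium 10 should add 1,2 to the ketone-like C2 carbonyl of 9 (C1 is a deactivated vinylogous ester), which forms C8–C8a and places the isopropoxy group next to the carbinol, hence at C7 and not C6. On heating, 11 should open by 4π conrotation with the hydroxyl turning outward, so that the pyranonyl group turns inward and the (Z)-dienylketene 12 closes ring A by thermal 6π electrocyclisation of its ketene carbon onto the enol-ether-like C5 of the pyranone (C4a–C5); enolisation of the doubly activated C4a–H then gives the aromatic 5,8-hydroquinone. The closest known reaction type is the Moore ring expansion of 4-aryl-, 4-heteroaryl- and 4-alkenyl-4-hydroxycyclobutenones made from squarates and organolithiums; a metalated 4-pyranone has not been shown as the nucleophile or as the 2π partner. No stereocentre results, since the carbinol centre of 11 and the alkene geometry of 12 are lost on aromatisation. The step needs site-selective metalation (secured by the bulky non-nucleophilic amide, −78 °C and the non-enolisable, hindered pivalate), carbonyl regioselectivity in 9 (electronic, as above) and outward rotation of the donor hydroxyl; the cold NH4Cl quench before the solvent switch avoids base-induced rearrangement of the adduct.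

Step 8
Reactants: 13 5,8-dihydroxy-7-isopropoxy-3-methoxy-2-(3-methoxy-4-pivaloyloxyphenyl)chromen-4-one
Product: 14 5-hydroxy-7-isopropoxy-3,8-dimethoxy-2-(3-methoxy-4-pivaloyloxyphenyl)chromen-4-one
Conditions: MeI (1.1 equiv), K2CO3 (1.2 equiv), acetone, rt, Ar
Reagents that add atoms: iodomethane, CI
Why: Selective Williamson methylation: the 8-OH is a free phenol whereas the 5-OH is held in a strong hydrogen bond to the C4 carbonyl and should not be alkylated under these mild conditions; exclusion of air prevents oxidation of the hydroquinone to the 5,8-quinone.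

Step 9
Reactants: 14 5-hydroxy-7-isopropoxy-3,8-dimethoxy-2-(3-methoxy-4-pivaloyloxyphenyl)chromen-4-one
Product: 15 5,7-dihydroxy-3,8-dimethoxy-2-(3-methoxy-4-pivaloyloxyphenyl)chromen-4-one
Conditions: BCl3 (3 equiv, 1 M in CH2Cl2), CH2Cl2, −78 → 0 °C; H2O/aq. NaHCO3 work-up
Reagents that add atoms: none
Why: Lewis-acid dealkylation with BCl3: secondary isopropyl aryl ethers are cleaved at low temperature by SN1-like collapse of the boron–ether complex, much faster than methyl ethers, while the 5-OH/C4=O pair is tied up as a boron chelate and the pivalate is inert.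

Step 10
Reactants: 15 5,7-dihydroxy-3,8-dimethoxy-2-(3-methoxy-4-pivaloyloxyphenyl)chromen-4-one
Product: 16 5-hydroxy-3,8-dimethoxy-7-(3-methylbut-2-enyloxy)-2-(3-methoxy-4-pivaloyloxyphenyl)chromen-4-one
Conditions: prenyl bromide (1.1 equiv), K2CO3 (1.2 equiv), acetone, rt
Reagents that add atoms: 1-bromo-3-methylbut-2-ene (prenyl bromide), CC(C)=CCBr
Why: Williamson etherification: the 7-OH, para to the C4 carbonyl, is the most acidic phenol and should be O-alkylated by prenyl bromide, whereas the chelated 5-OH stays untouched.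

Step 11
Reactants: 16 5-hydroxy-3,8-dimethoxy-7-(3-methylbut-2-enyloxy)-2-(3-methoxy-4-pivaloyloxyphenyl)chromen-4-one
Product: 17 3,5,8-trimethoxy-7-(3-methylbut-2-enyloxy)-2-(3-methoxy-4-pivaloyloxyphenyl)chromen-4-one
Conditions: Me2SO4 (3 equiv), anhydrous K2CO3, acetone, reflux
Reagents that add atoms: dimethyl sulfate, COS(=O)(=O)OC
Why: Forcing Williamson methylation with dimethyl sulfate and anhydrous carbonate is the classical way to alkylate the hydrogen-bonded 5-OH of flavones, and the anhydrous, non-nucleophilic medium should leave the pivalate and the prenyl ether intact.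

Step 12
Reactants: 17 3,5,8-trimethoxy-7-(3-methylbut-2-enyloxy)-2-(3-methoxy-4-pivaloyloxyphenyl)chromen-4-one
Product: 18 2-(4-hydroxy-3-methoxyphenyl)-3,5,8-trimethoxy-7-(3-methylbut-2-enyloxy)chromen-4-one (4'-hydroxy-3,5,8,3'-tetramethoxy-7-prenyloxyflavone)
Conditions: K2CO3 (2 equiv), MeOH, rt
Reagents that add atoms: none
Why: Base-mediated transesterification (methanolysis) of the aryl pivalate, whose phenoxide leaving group is stabilised by conjugation with the chromone, should free the 4'-OH without touching the methyl or prenyl ethers.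

**Compound list**
1 | 3-hydroxy-4H-pyran-4-one (pyromeconic acid) | O=c1ccocc1O | starting material
2 | 2-bromo-3-hydroxy-4H-pyran-4-one | O=c1ccoc(Br)c1O | intermediate
3 | 2-bromo-3-methoxy-4H-pyran-4-one | COc1c(Br)occc1=O | intermediate
4 | 2-methoxy-4-(4,4,5,5-tetramethyl-1,3,2-dioxaborolan-2-yl)phenol | COc1cc(B2OC(C)(C)C(C)(C)O2)ccc1O | starting material
5 | 2-(4-hydroxy-3-methoxyphenyl)-3-methoxy-4H-pyran-4-one | COc1cc(-c2occc(=O)c2OC)ccc1O | intermediate
6 | 2-methoxy-4-(3-methoxy-4-oxo-4H-pyran-2-yl)phenyl pivalate | COc1cc(-c2occc(=O)c2OC)ccc1OC(=O)C(C)(C)C | intermediate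
7 | 3,4-diisopropoxycyclobut-3-ene-1,2-dione (diisopropyl squarate) | CC(C)OC1=C(OC(C)C)C(=O)C1=O | starting material
8 | 4-hydroxy-2,3-diisopropoxycyclobut-2-en-1-one (racemic) | CC(C)OC1=C(OC(C)C)C(O)C1=O | intermediate
9 | 3-isopropoxycyclobut-3-ene-1,2-dione | CC(C)OC1=CC(=O)C1=O | intermediate
10 | 2-methoxy-4-(6-lithio-3-methoxy-4-oxo-4H-pyran-2-yl)phenyl pivalate | COc1cc(-c2oc([Li])cc(=O)c2OC)ccc1OC(=O)C(C)(C)C | intermediate
11 | 4-[6-(1-hydroxy-2-isopropoxy-4-oxocyclobut-2-en-1-yl)-3-methoxy-4-oxo-4H-pyran-2-yl]-2-methoxyphenyl pivalate (racemic) | COc1cc(-c2oc(C3(O)C(=O)C=C3OC(C)C)cc(=O)c2OC)ccc1OC(=O)C(C)(C)C | intermediate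
12 | 4-{6-[(1Z)-1-hydroxy-2-isopropoxy-4-oxobuta-1,3-dien-1-yl]-3-methoxy-4-oxo-4H-pyran-2-yl}-2-methoxyphenyl pivalate | COc1cc(-c2oc(/C(O)=C(/OC(C)C)C=C=O)cc(=O)c2OC)ccc1OC(=O)C(C)(C)C | intermediate
13 | 5,8-dihydroxy-7-isopropoxy-3-methoxy-2-(3-methoxy-4-pivaloyloxyphenyl)chromen-4-one | COc1cc(-c2oc3c(O)c(OC(C)C)cc(O)c3c(=O)c2OC)ccc1OC(=O)C(C)(C)C | intermediate
14 | 5-hydroxy-7-isopropoxy-3,8-dimethoxy-2-(3-methoxy-4-pivaloyloxyphenyl)chromen-4-one | COc1cc(-c2oc3c(OC)c(OC(C)C)cc(O)c3c(=O)c2OC)ccc1OC(=O)C(C)(C)C | intermediate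
15 | 5,7-dihydroxy-3,8-dimethoxy-2-(3-methoxy-4-pivaloyloxyphenyl)chromen-4-one | COc1cc(-c2oc3c(OC)c(O)cc(O)c3c(=O)c2OC)ccc1OC(=O)C(C)(C)C | intermediate
16 | 5-hydroxy-3,8-dimethoxy-7-(3-methylbut-2-enyloxy)-2-(3-methoxy-4-pivaloyloxyphenyl)chromen-4-one | COc1cc(-c2oc3c(OC)c(OCC=C(C)C)cc(O)c3c(=O)c2OC)ccc1OC(=O)C(C)(C)C | intermediate
17 | 3,5,8-trimethoxy-7-(3-methylbut-2-enyloxy)-2-(3-methoxy-4-pivaloyloxyphenyl)chromen-4-one | COc1cc(-c2oc3c(OC)c(OCC=C(C)C)cc(OC)c3c(=O)c2OC)ccc1OC(=O)C(C)(C)C | intermediate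
18 | 2-(4-hydroxy-3-methoxyphenyl)-3,5,8-trimethoxy-7-(3-methylbut-2-enyloxy)chromen-4-one | COc1cc(-c2oc3c(OC)c(OCC=C(C)C)cc(OC)c3c(=O)c2OC)ccc1O | target

**Step count and risks**

Total: 12 steps. Longest linear sequence: 10 steps (steps 1–4 and 7–12); steps 5–6 make the second fragment.

Most likely to fail:

1. Step 7. Metalation may occur at the wrong site, or the vinyl-lithium may attack a second molecule of 6 (pivalate carbonyl, conjugate addition to the pyranone). Addition to 9 may go by 1,4-addition–elimination at the alkoxy-bearing carbon in place of 1,2-addition. On heating, inward rotation of the hydroxyl would lead to furanone formation in place of closure of ring A.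
Fallback (known chemistry): ring A is taken from a phloroglucinol, ring C is closed onto it, and the 8-oxygen is put in afterwards by Elbs oxidation. This sequence does not set out from a numbered compound: 6 and 9, and with them 1–5, 7 and 8, are set aside. It starts from commercial 2-methoxy-1-(2,4,6-trihydroxyphenyl)ethanone and 4-benzyloxy-3-methoxybenzoic acid, and it comes back to the route at 14. The acid is dehydrated with DCC to 4-benzyloxy-3-methoxybenzoic anhydride F1. Allan–Robinson condensation of the ketone with this anhydride and triethylamine at about 160 °C, followed by brief alkaline hydrolysis of O-aroyl groups, should give 2-(4-benzyloxy-3-methoxyphenyl)-5,7-dihydroxy-3-methoxychromen-4-one F2. 2-Bromopropane with K2CO3 in DMF alkylates only the non-chelated 7-OH to 2-(4-benzyloxy-3-methoxyphenyl)-5-hydroxy-7-isopropoxy-3-methoxychromen-4-one F3. Elbs persulfate oxidation (K2S2O8, aqueous KOH/pyridine) attacks para to the 5-OH and forms 2-(4-benzyloxy-3-methoxyphenyl)-5-hydroxy-7-isopropoxy-3-methoxy-4-oxochromen-8-yl hydrogen sulfate F4. Warm dilute HCl hydrolyses it to 2-(4-benzyloxy-3-methoxyphenyl)-5,8-dihydroxy-7-isopropoxy-3-methoxychromen-4-one F5. Methylation as in step 8 gives 2-(4-benzyloxy-3-methoxyphenyl)-5-hydroxy-7-isopropoxy-3,8-dimethoxychromen-4-one F6. Hydrogenolysis (H2, Pd/C) frees the 4'-phenol to 5-hydroxy-2-(4-hydroxy-3-methoxyphenyl)-7-isopropoxy-3,8-dimethoxychromen-4-one F7. Pivaloyl chloride/Et3N then acylates this phenol (the 5-OH is chelated) to give 14.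

2. Step 9. Over-dealkylation: once boron is bound to the molecule, the crowded 8-O-methyl group (flanked by O7 and O1) or the 3-O-methyl group may be cleaved along with the isopropyl group.
Fallback: sets out from 13 and comes back at 17. The isopropyl group is removed before any ring-A methyl ether exists, and the 7- and 8-oxygens are then told apart by acidity instead of by ether type. BCl3 on 13 should give 5,7,8-trihydroxy-3-methoxy-2-(3-methoxy-4-pivaloyloxyphenyl)chromen-4-one F8. One equivalent of prenyl bromide with KHCO3 in DMF under argon should alkylate the 7-OH (para to the C4 carbonyl, a vinylogous acid) to 5,8-dihydroxy-3-methoxy-7-(3-methylbut-2-enyloxy)-2-(3-methoxy-4-pivaloyloxyphenyl)chromen-4-one F9. Exhaustive methylation of both remaining hydroxyls (Me2SO4, K2CO3, refluxing acetone) gives 17.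

3. Step 11. Under the forcing basic conditions needed for the hydrogen-bonded 5-OH, the pivaloyl group may be lost and the liberated 4'-phenol methylated; conversion may also stay incomplete.
Fallback: sets out from 16 and comes back at the target 18. The ester is exchanged for a base-inert silyl ether before the methylation. K2CO3/MeOH removes the pivalate to give 5-hydroxy-2-(4-hydroxy-3-methoxyphenyl)-3,8-dimethoxy-7-(3-methylbut-2-enyloxy)chromen-4-one F10. TIPSCl/imidazole silylates only the free 4'-OH to 5-hydroxy-3,8-dimethoxy-7-(3-methylbut-2-enyloxy)-2-(3-methoxy-4-triisopropylsilyloxyphenyl)chromen-4-one F11. NaH/MeI in THF methylates the 5-OH to 3,5,8-trimethoxy-7-(3-methylbut-2-enyloxy)-2-(3-methoxy-4-triisopropylsilyloxyphenyl)chromen-4-one F12. TBAF then gives 18.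

Further compounds
F1 | step 7 | 4-benzyloxy-3-methoxybenzoic anhydride | COc1cc(C(=O)OC(=O)c2ccc(OCc3ccccc3)c(OC)c2)ccc1OCc1ccccc1
F2 | step 7 | 2-(4-benzyloxy-3-methoxyphenyl)-5,7-dihydroxy-3-methoxychromen-4-one | COc1cc(-c2oc3cc(O)cc(O)c3c(=O)c2OC)ccc1OCc1ccccc1
F3 | step 7 | 2-(4-benzyloxy-3-methoxyphenyl)-5-hydroxy-7-isopropoxy-3-methoxychromen-4-one | COc1cc(-c2oc3cc(OC(C)C)cc(O)c3c(=O)c2OC)ccc1OCc1ccccc1
F4 | step 7 | 2-(4-benzyloxy-3-methoxyphenyl)-5-hydroxy-7-isopropoxy-3-methoxy-4-oxochromen-8-yl hydrogen sulfate | COc1cc(-c2oc3c(OS(=O)(=O)O)c(OC(C)C)cc(O)c3c(=O)c2OC)ccc1OCc1ccccc1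
F5 | step 7 | 2-(4-benzyloxy-3-methoxyphenyl)-5,8-dihydroxy-7-isopropoxy-3-methoxychromen-4-one | COc1cc(-c2oc3c(O)c(OC(C)C)cc(O)c3c(=O)c2OC)ccc1OCc1ccccc1
F6 | step 7 | 2-(4-benzyloxy-3-methoxyphenyl)-5-hydroxy-7-isopropoxy-3,8-dimethoxychromen-4-one | COc1cc(-c2oc3c(OC)c(OC(C)C)cc(O)c3c(=O)c2OC)ccc1OCc1ccccc1
F7 | step 7 | 5-hydroxy-2-(4-hydroxy-3-methoxyphenyl)-7-isopropoxy-3,8-dimethoxychromen-4-one | COc1cc(-c2oc3c(OC)c(OC(C)C)cc(O)c3c(=O)c2OC)ccc1O
F8 | step 9 | 5,7,8-trihydroxy-3-methoxy-2-(3-methoxy-4-pivaloyloxyphenyl)chromen-4-one | COc1cc(-c2oc3c(O)c(O)cc(O)c3c(=O)c2OC)ccc1OC(=O)C(C)(C)C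
F9 | step 9 | 5,8-dihydroxy-3-methoxy-7-(3-methylbut-2-enyloxy)-2-(3-methoxy-4-pivaloyloxyphenyl)chromen-4-one | COc1cc(-c2oc3c(O)c(OCC=C(C)C)cc(O)c3c(=O)c2OC)ccc1OC(=O)C(C)(C)C
F10 | step 11 | 5-hydroxy-2-(4-hydroxy-3-methoxyphenyl)-3,8-dimethoxy-7-(3-methylbut-2-enyloxy)chromen-4-one | COc1cc(-c2oc3c(OC)c(OCC=C(C)C)cc(O)c3c(=O)c2OC)ccc1O
F11 | step 11 | 5-hydroxy-3,8-dimethoxy-7-(3-methylbut-2-enyloxy)-2-(3-methoxy-4-triisopropylsilyloxyphenyl)chromen-4-one | COc1cc(-c2oc3c(OC)c(OCC=C(C)C)cc(O)c3c(=O)c2OC)ccc1O[Si](C(C)C)(C(C)C)C(C)C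
F12 | step 11 | 3,5,8-trimethoxy-7-(3-methylbut-2-enyloxy)-2-(3-methoxy-4-triisopropylsilyloxyphenyl)chromen-4-one | COc1cc(-c2oc3c(OC)c(OCC=C(C)C)cc(OC)c3c(=O)c2OC)ccc1O[Si](C(C)C)(C(C)C)C(C)C
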